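The numbers in the tables are simulated on assumed constants; noise was put on by code.

| flask | starting material | solid reagent | remark | time |
|---|---|---|---|---|
| oak | 5.0 × 10⁻⁴ M | 0.91 mM | run made earlier |  |
| maple | 5.0 × 10⁻⁴ M | 1.4 mM | run made earlier |  |
| flask | 5.0 × 10⁻⁴ M | 0.650 mM |  | 3.0 min |

| run | time / min | isomer of the product / % | target / % |
|---|---|---|---|
| oak | 0.250 | 5 | 17 |
| oak | 0.667 | 14 | 32 |
| oak | 1.50 | 31 | 29 |
| oak | 4.00 | 65 | 15 |
| maple | 0.417 | 9 | 26 |
| maple | 1.33 | 31 | 32 |
| maple | 2.50 | 47 | 21 |
| maple | 4.00 | 67 | 19 |

(readings scatter by 2 percentage points)

- as a solid, counted per litre of solution: solid reagent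
- the earlier runs were read with a standard deviation of 2 percentage points
- at the start none of the solid reagent is in solution

- ratio of isomer of the product to target at 5.0 s
- ratio of isomer of the product to target at 30 s
- ratio of isomer of the product to target at 3.0 min
- which of isomer of the product and target there is more of at 3.0 min

1. The reading at 3.0 min falls late in the earlier runs, where the target is sinking and the isomer of the product climbing. So I take the end state to be mostly isomer, with the target as the kinetic product and the isomer as the thermodynamic one. What remains is how far along the flask is.

2. Turn the question round: for the target to lead at 3.0 min, the two would have to stand level later than that. Interpolating between readings, they stand level at 1.42 min in oak and 1.37 min in maple. I take 1.40 min, and the asked time is about twice that.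

3. How far past level? I use the doubling time of the ratio, the time in which isomer over target doubles. From the first and last readings it is 0.966 min in oak and 1.07 min in maple, so 1.02 min. The flask holds less solid reagent than either run, so its loading lies outside theirs, and I carry this time over as an assumption. Doubling from one at the level time gives 2.98 at 3.0 min, with the isomer ahead. I commit to this for the late ratio; the early ratios lie outside it.

4. The forecast gives 0.17, 0.38 and 2.8, with isomer of the product ahead: “I expect the flask to behave the same, assuming solid remains.” Its late ratio is lower than mine.

5. The flask gives 0.227, 0.398 and 3.19, with isomer at 50.0 % against target at 15.6 %. They stand level at 1.36 min.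

    starting material + coupling partner ⇌ target (K = 3300 M⁻¹, k = 180 M⁻¹ s⁻¹)
    starting material + coupling partner ⇌ isomer of the product (K = 4.60 × 10⁵ M⁻¹, k = 37.0 M⁻¹ s⁻¹)
    coupling partner ⇌ dormant form (K = 1.50, k = 0.0160 s⁻¹)
    solid reagent ⇌ coupling partner, rate k4*(cs4 - [coupling partner]) while solid is left; crystals form when [coupling partner] > cs4 (solubility = 0.230 mM, k = 0.160 s⁻¹)

6. From that level time, the doubling time gives 3.05 for this flask. A neighbouring flask is charged with 8.5 × 10⁻⁴ M of starting material, more than its solid reagent, and is otherwise the same. My reckoning holds no term for that charge, so it stays at 2.98, and the neighbour gives 3.42. Isomer there reaches 41.3 % against target at 12.1 %, while starting material holds the most, 46.6 %.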